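All runs stem from a simulated flask on assumed constants; scatter was added.

Treat X, the monomer, as a tank draining with one time constant τ, the time in which it falls by the factor e, and replace the steady feed by a single charge at the feed's mean time.

| flask | X | E | remark | time |
|---|---|---|---|---|
| teal | 0.80 M (fed, over 6.0 min) | 10 mol% | run made earlier; the fed solution adds 1.0 times the starting volume |  |
| red | 1.2 M (fed, over 6.0 min) | 10 mol% | run made earlier; the fed solution adds 1.0 times the starting volume |  |
| blue | 1.6 M (fed, over 6.0 min) | 15 mol% | run made earlier; the fed solution adds 1.0 times the starting volume |  |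
| flask | 1.6 M (fed, over 6.0 min) | 10 mol% | the fed solution adds 1.0 times the starting volume | 1.0 h |

- teal (time / min: L / %, X / %): 8.00: 1.2, 70.8; 15.0: 3.4, 43.5; 25.0: 5.5, 19.9; 30.0: 5.6, 14.7; 40.0: 6.3, 7.1; 50.0: 8.2, 3.0; 60.0: 6.5, 2.1
- red (time / min: L / %, X / %): 3.00: 1.2, 45.3; 10.0: 3.2, 60.6; 15.0: 6.0, 41.9; 25.0: 9.1, 20.4; 40.0: 11.6, 4.7; 50.0: 10.7, 1.7; 60.0: 11.8, 0
- blue (time / min: L / %, X / %): 5.00: 3.1, 69.8; 10.0: 4.7, 58.0; 15.0: 10.5, 37.4; 30.0: 20.6, 7.8; 60.0: 23.1, 1.2

(readings scatter by 1 percentage point)

- charges are per starting volume, the dose included; the dosed solution carries all of it
- the average divides the monomer in chains by the number of chains begun, living and dead together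
- what was read earlier has a scatter of 1 percentage point, one standard deviation
- the earlier runs do not show the number of chains; that part of a forecast is a guess
- percentages count the whole charge, also what has not yet gone in

1. average number of monomer units in a chain (chains begun, living or dead) at 1.0 h
2. part of the X that has reacted at 1.0 h

I read τ late in the decay: it was longer in the teal run, 13.8 min, than in the blue run, 9.57 min. The flask held more X than teal and a lower loading of E, the initiator, than blue, so I took these as its upper and lower bounds. They left between 1.60% and 0.259% of the X at the asked time. With the charge diluted into the final volume, they gave between 459 M·s and 662 M·s for the exposure A, the time integral of the X concentration. For chain length I took a floor: each chain begun uses one E, so the average is at least L, the monomer in chains, over the E charged. The last reading of the red run, with less X at the same loading, gave 1.18 for that ratio, and I took this as the flask's floor. The earlier runs do not show the number of chains, so I set no ceiling on the chain length.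

The forecast said an average chain of 2.6 with 99% of the X reacted, adding “This is only a guess”. That left 1.00% of the X, inside my bracket, and its chain length stood above my floor.

The flask gave an average chain of 9.60 with 99.3% of the X reacted, so 0.67% of the X was left, inside the bracket.

    X + E → Q + L (k = 3.40 × 10⁻⁴ L mol⁻¹ s⁻¹)
    X + Q → L + Q, rate k2*[Q]*[X] (k = 0.0270 L mol⁻¹ s⁻¹)
    X → Z (k = 0.00110 s⁻¹)
    X → D (k = 8.70 × 10⁻⁶ s⁻¹)

With E still at 81.1% of its charge, chains start roughly in step with A, so the mean chain has half of A to grow in. The average is then roughly one plus the growth constant 0.027 L mol⁻¹ s⁻¹ times that half, which gives 7.20 to 9.94 around the flask's 9.60. The loss of X to the side product Z shortens the chains: taken away, the same flask gives 22.2 rather than 9.60.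

For the neighbour charged with 0.40 M of X, the upper exposure scaled to that charge gives 166 M·s, so an average of about 3.24. The computed value is 3.46.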